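## The problem

Target 16 is an acyclic 8-O-4′ neolignan. A guaiacyl ring A carries the chain C7–C8–C9. The C8 oxygen is bound to C4′ of a syringyl-type ring B (2,6-dimethoxy, with a 3-hydroxypropyl chain C7′–C9′ para to the ether oxygen). O4 of ring A is etherified with C2 of glycerol, an achiral CH(CH2OH)2 unit.

There are only two stereocentres, the benzylic carbinol C7 (S) and the aryloxy carbon C8 (R). They are vicinal and erythro: 7-OH and 8-OAr lie anti in the zigzag Ar–C7–C8–C9. Nothing else in the molecule can relay stereochemistry to them, so relative and absolute control must both come from the step that makes them.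

The erythro relation is the awkward one. Closed-transition-state boron aldols give the 7,8-syn (threo) series, and outer-sphere reductions of a C7 ketone are expected to favour threo as well (polar Felkin–Anh). The C8–O bond leads to a di-ortho-substituted phenol, a poor nucleophile at a secondary carbon. C8 epimerises whenever C7 or C9 is a carbonyl. The C7 alcohol is a p-alkoxybenzylic alcohol that ionises in acid, and five hydroxyl groups need economical protection.

The feature that makes the key step possible: C7 and C8 each carry one hydrogen, C7 bears OH and C8 bears the ring-B oxygen. Syn addition of H (to C8) and OH (to C7) across a C7=C8 enol ether in which ring A and the ring-B oxygen are cis (Z) gives exactly the erythro pair. The C9′ alcohol of ring B is likewise the anti-Markovnikov hydration product of an allyl group (C8′=C9′), so one borane oxidation can deliver both.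

## Retrosynthesis

**16 ⇐ 15.** Three O–Si bonds are cut (the two glycerol oxygens and O9). Fluoride is preferred to acid-labile acetals because the C7 p-alkoxybenzylic alcohol must not see acid. The forward reaction only has to remove silicon.

**15 ⇐ 12 (key disconnection).** The C7–OH and C8–H bonds are cut together, and with them C9′–OH and C8′–H of the side chain. All four are formed by adding H–B across C=C and exchanging B for O. Cutting C7–C8 instead (aldol) would need anti-glycolate enolate control. Cutting C8–OAr would need SN2 by the hindered phenol at a secondary stereocentre. The chosen cut needs neither. Precursor 12 has no stereocentre, only a Z double bond that can be set under thermodynamic control, and an allyl group that comes with commercial phenol 5. The forward reaction must place boron on C7, add syn, choose one alkene face, and treat the terminal alkene separately.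

**12 ⇐ 11 ⇐ 10.** The O9–Si bond and the ester oxidation level are adjusted. A free allylic OH would consume and redirect the chiral borane, and an ester would be reduced by it. C9 is therefore reduced first and capped with the same silyl group used on the glycerol unit. The Z geometry is untouched.

**10 ⇐ 8 ⇐ 7 + 4.** The C7=C8 bond is cut as an ester aldol followed by elimination. No stereochemical demand is placed on the C–C bond formation. Both diastereomers of aldol 8 are meant to converge, through an E1cB elimination, on the acrylate 10 with ring A trans to the ester (Z).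

**7 ⇐ 5 + 6.** The ring-B O–C8 bond is cut while C8 is still a primary carbon (bromoacetate 6). Here even a 2,6-dimethoxyphenoxide alkylates readily. This removes the hindered-ether problem before any stereocentre exists.

**4 ⇐ 3 + 2; 2 ⇐ 1.** The ring-A O4–C bond is made by a Mitsunobu reaction of vanillin 3 with the symmetric secondary alcohol 2. Inversion is irrelevant because the carbinol carbon is not stereogenic. Alcohol 2 comes from glycerol 1 by silylation of the two primary hydroxyls.

## Roads not taken

**Alternative 1:** Cut C7–C8 as an auxiliary-controlled glycolate aldol, the route most chemists would draw first. The acyl oxazolidinone A1 (from the acid of 7 and the auxiliary of the enantiomeric series that leads to the (2S,3S)-adduct A2 under anti-selective conditions) would add to aldehyde 4. The dependable boron Z-enolate reacts through a Zimmerman–Traxler chair and gives the 2,3-syn adduct, which here is the threo series. The target needs the anti adduct A2. That requires the less general anti-glycolate protocols, whose transition states are sensitive to a chelating, bulky 2,6-dimethoxyaryloxy group, or a later inversion at the SN1-prone C7. It also costs auxiliary attachment and reductive removal. In the chosen plan the relative configuration follows from alkene geometry and the stereospecificity of a syn addition, not from enolate geometry.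

**Alternative 2:** Cut C8–OAr. Asymmetric dihydroxylation of the (E)-cinnamate A3 (from 4) gives the threo diol A4 reliably. Phenol 5 would then have to displace an activated 8-oxygen, such as the 2-nosylate A5, with inversion. With 7-OH free, base closes A5 to the cis-glycidate, and an electron-rich 3-arylglycidate opens at benzylic C7, giving the wrong ether regioisomer. Protecting 7-OH adds steps and makes C8 more crowded for a di-ortho-substituted phenoxide, so elimination competes. The chosen plan forms the hindered ether at a CH2 group and never does substitution at a stereocentre.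

**Alternative 3:** Cut the C7–H bond and rely on dynamic kinetic resolution. The racemic α-aryloxy β-keto ester A6 (from 8 by oxidation) would be reduced by Noyori–Ikariya transfer hydrogenation while C8 racemises. This is convergent and catalytic. But the outer-sphere hydride transfer is expected to follow the polar Felkin–Anh arrangement (C8–O bond anti to hydride), as the closest α-alkoxy β-keto ester cases do, and that leads to the 7,8-syn hydroxy ester A7, the threo series. Correcting this would mean inverting the ionisable benzylic C7 or epimerising C8 next to an ester with retro-aldol risk. The chosen plan obtains erythro by construction.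

Key step: step 8

Assumption: the facial sense of IpcBH2 addition is taken from the empirical model for trans- and trisubstituted alkenes (reagent from (1R)-(+)-α-pinene, boron to the C7 Si face of 12). Should the opposite sense be found, the reagent from (1S)-(−)-α-pinene is used in the same step.

## Route

Step 1
Reactants: 1 glycerol
Product: 2 1,3-bis(tert-butyldimethylsilyloxy)propan-2-ol
Conditions: TBSCl (2.05 equiv), imidazole, DMF, 0 °C
Reagents that add atoms: tert-butyldimethylsilyl chloride, CC(C)(C)[Si](C)(C)Cl
Why: Silylation of the two primary hydroxyls of a triol is faster than that of the flanked secondary one, so the symmetric bis-ether should dominate (selective silyl ether formation).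

Step 2
Reactants: 3 vanillin; 2 1,3-bis(tert-butyldimethylsilyloxy)propan-2-ol
Product: 4 4-{[1,3-bis(tert-butyldimethylsilyloxy)propan-2-yl]oxy}-3-methoxybenzaldehyde
Conditions: PPh3, DIAD, THF, 0 °C → 40 °C
Reagents that add atoms: none
Why: Mitsunobu etherification; vanillin is an acidic phenol (p-formyl) and so a good pronucleophile for a hindered secondary alcohol, and the carbinol carbon is not stereogenic, so inversion has no consequence.

Step 3
Reactants: 5 4-allyl-2,6-dimethoxyphenol; 6 ethyl bromoacetate
Product: 7 ethyl 2-(4-allyl-2,6-dimethoxyphenoxy)acetate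
Conditions: K2CO3, acetone, reflux
Reagents that add atoms: none
Why: Williamson ether synthesis; the di-ortho-substituted phenoxide is hindered but alkylates cleanly at an unhindered primary α-halo ester, which installs the future C8–O bond before C8 is a stereocentre.

Step 4
Reactants: 7 ethyl 2-(4-allyl-2,6-dimethoxyphenoxy)acetate; 4 4-{[1,3-bis(tert-butyldimethylsilyloxy)propan-2-yl]oxy}-3-methoxybenzaldehyde
Product: 8 ethyl 2-(4-allyl-2,6-dimethoxyphenoxy)-3-(4-{[1,3-bis(tert-butyldimethylsilyloxy)propan-2-yl]oxy}-3-methoxyphenyl)-3-hydroxypropanoate (mixture of racemic diastereomers)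
Conditions: LDA, THF, −78 °C; then 4, −78 °C; aq NH4Cl
Reagents that add atoms: none
Why: Lithium ester-enolate aldol addition to a non-enolisable aromatic aldehyde; the diastereomer ratio is irrelevant because both stereocentres are erased in step 5, and silyl ethers and the allyl group tolerate LDA at −78 °C.

Step 5
Reactants: 8 ethyl 2-(4-allyl-2,6-dimethoxyphenoxy)-3-aryl-3-hydroxypropanoate (diastereomer mixture)
Product: 10 ethyl (Z)-2-(4-allyl-2,6-dimethoxyphenoxy)-3-(4-{[1,3-bis(tert-butyldimethylsilyloxy)propan-2-yl]oxy}-3-methoxyphenyl)prop-2-enoate, via benzylic mesylate 9 (not isolated)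
Conditions: MsCl, Et3N, CH2Cl2, 0 °C; then DBU, rt
Reagents that add atoms: none
Why: Sulfonylation then E1cB elimination through the ester enolate (the C8–H is acidic, the benzylic leaving group is labile), which should funnel both diastereomers into the more stable alkene with ring A trans to the ester, i.e. cis to the aryloxy group (Z). Any E isomer is removed here or after step 6.

Step 6
Reactants: 10 ethyl (Z)-2-aryloxy-3-arylprop-2-enoate
Product: 11 (Z)-2-(4-allyl-2,6-dimethoxyphenoxy)-3-(4-{[1,3-bis(tert-butyldimethylsilyloxy)propan-2-yl]oxy}-3-methoxyphenyl)prop-2-en-1-ol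
Conditions: DIBAL-H (2.5 equiv), CH2Cl2, −78 → −40 °C; Rochelle salt
Reagents that add atoms: none
Why: 1,2-reduction of a conjugated ester to the allylic alcohol by DIBAL-H, with retention of alkene geometry; the acid-sensitive enol ether is handled under neutral or basic conditions throughout.

Step 7
Reactants: 11 (Z)-2-aryloxy-3-arylprop-2-en-1-ol
Product: 12 (Z)-tert-butyldimethylsilyl ether of 11
Conditions: TBSCl, imidazole, DMF, rt
Reagents that add atoms: tert-butyldimethylsilyl chloride, CC(C)(C)[Si](C)(C)Cl
Why: Standard silylation of a primary allylic alcohol; it removes the only O–H that would consume or redirect the chiral borane and gives one protecting-group type for the final step.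

Step 8
Reactants: 12 (Z)-enol ether bearing the allyl group
Product: 15 (1S,2R)-1-(4-{[1,3-bis(tert-butyldimethylsilyloxy)propan-2-yl]oxy}-3-methoxyphenyl)-3-(tert-butyldimethylsilyloxy)-2-[4-(3-hydroxypropyl)-2,6-dimethoxyphenoxy]propan-1-ol, via B-alkyl-9-BBN adduct 13 (not isolated), via C7-isopinocampheylborane 14 (not isolated)
Conditions: 9-BBN (1.05 equiv), THF, 0 °C → rt; then IpcBH2 [from (1R)-(+)-α-pinene, freed from its TMEDA adduct, BF3-free], THF, −25 → 0 °C; then aq NaOH, 30% H2O2, 0 °C → rt
Reagents that add atoms: hydrogen peroxide, OO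
Why: 9-BBN first hydroborates only the terminal C8′=C9′ bond (boron on C9′, 13); IpcBH2 then adds H–B across C7=C8 through the concerted four-centre transition state (14), and alkaline peroxide replaces every C–B bond by C–O with retention. The closest known reaction types are the asymmetric hydroboration of trisubstituted alkenes with monoisopinocampheylborane and the hydroboration–oxidation of acyclic enol ethers with isopinocampheylboranes to β-alkoxy alcohols. No ring is closed. C7 is set by the reagent, which must select the C7 Si face of the enol ether. C8 is set relative to C7 without further selection, because H and B are delivered suprafacially and ring A and the ring-B oxygen are cis in 12, so H on C8 and O on C7 end up syn, which is the erythro (7S,8R) pair. Boron goes to C7 because it is the less substituted alkene carbon and because the ring-B oxygen on C8 stabilises the positive charge that develops there in the transition state. Chemoselectivity between the two alkenes comes from the order of addition and from the strong preference of 9-BBN for a terminal over a hindered trisubstituted alkene. The step needs geometrically pure 12 (any E isomer would give threo material) and a cold oxidation to outrun β-elimination of the aryloxy group from 14.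

Step 9
Reactants: 15 tris-silyl ether diol
Product: 16 (1S,2R)-1-{4-[(1,3-dihydroxypropan-2-yl)oxy]-3-methoxyphenyl}-2-[4-(3-hydroxypropyl)-2,6-dimethoxyphenoxy]propane-1,3-diol (target)
Conditions: TBAF (4 equiv), THF, 0 °C → rt
Reagents that add atoms: none
Why: Fluoride-mediated cleavage of all three Si–O bonds; the conditions are non-acidic, so the p-alkoxybenzylic C7 alcohol cannot ionise, and neither stereocentre is adjacent to a carbonyl.

## Compound list

1 | glycerol | OCC(O)CO | starting material
2 | 1,3-bis(tert-butyldimethylsilyloxy)propan-2-ol | CC(C)(C)[Si](C)(C)OCC(O)CO[Si](C)(C)C(C)(C)C | intermediate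
3 | vanillin | COc1cc(C=O)ccc1O | starting material
4 | 4-{[1,3-bis(tert-butyldimethylsilyloxy)propan-2-yl]oxy}-3-methoxybenzaldehyde | COc1cc(C=O)ccc1OC(CO[Si](C)(C)C(C)(C)C)CO[Si](C)(C)C(C)(C)C | intermediate
5 | 4-allyl-2,6-dimethoxyphenol | COc1cc(CC=C)cc(OC)c1O | starting material
6 | ethyl bromoacetate | CCOC(=O)CBr | starting material
7 | ethyl 2-(4-allyl-2,6-dimethoxyphenoxy)acetate | CCOC(=O)COc1c(OC)cc(CC=C)cc1OC | intermediate
8 | ethyl 2-(4-allyl-2,6-dimethoxyphenoxy)-3-aryl-3-hydroxypropanoate (diastereomer mixture, racemic) | CCOC(=O)C(Oc1c(OC)cc(CC=C)cc1OC)C(O)c1ccc(OC(CO[Si](C)(C)C(C)(C)C)CO[Si](C)(C)C(C)(C)C)c(OC)c1 | intermediate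
9 | 3-methanesulfonate of 8 (not isolated) | CCOC(=O)C(Oc1c(OC)cc(CC=C)cc1OC)C(OS(C)(=O)=O)c1ccc(OC(CO[Si](C)(C)C(C)(C)C)CO[Si](C)(C)C(C)(C)C)c(OC)c1 | intermediate
10 | ethyl (Z)-2-(4-allyl-2,6-dimethoxyphenoxy)-3-arylprop-2-enoate | CCOC(=O)/C(Oc1c(OC)cc(CC=C)cc1OC)=C/c1ccc(OC(CO[Si](C)(C)C(C)(C)C)CO[Si](C)(C)C(C)(C)C)c(OC)c1 | intermediate
11 | (Z)-2-(4-allyl-2,6-dimethoxyphenoxy)-3-arylprop-2-en-1-ol | OC/C(Oc1c(OC)cc(CC=C)cc1OC)=C/c1ccc(OC(CO[Si](C)(C)C(C)(C)C)CO[Si](C)(C)C(C)(C)C)c(OC)c1 | intermediate
12 | (Z)-tert-butyldimethylsilyl ether of 11 | CC(C)(C)[Si](C)(C)OC/C(Oc1c(OC)cc(CC=C)cc1OC)=C/c1ccc(OC(CO[Si](C)(C)C(C)(C)C)CO[Si](C)(C)C(C)(C)C)c(OC)c1 | intermediate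
13 | B-(3-arylpropyl)-9-BBN adduct of 12 (not isolated) | CC(C)(C)[Si](C)(C)OC/C(Oc1c(OC)cc(CCCB2C3CCCC2CCC3)cc1OC)=C/c1ccc(OC(CO[Si](C)(C)C(C)(C)C)CO[Si](C)(C)C(C)(C)C)c(OC)c1 | intermediate
14 | C7-(isopinocampheyl)borane of 13, 7S,8S (not isolated) | C[C@@H]1[C@H]2C[C@H](C2(C)C)C[C@H]1B[C@@H](c1ccc(OC(CO[Si](C)(C)C(C)(C)C)CO[Si](C)(C)C(C)(C)C)c(OC)c1)[C@@H](CO[Si](C)(C)C(C)(C)C)Oc1c(OC)cc(CCCB2C3CCCC2CCC3)cc1OC | intermediate
15 | (1S,2R)-tris-silyl ether diol | COc1cc([C@H](O)[C@@H](CO[Si](C)(C)C(C)(C)C)Oc2c(OC)cc(CCCO)cc2OC)ccc1OC(CO[Si](C)(C)C(C)(C)C)CO[Si](C)(C)C(C)(C)C | intermediate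
16 | (1S,2R)-1-{4-[(1,3-dihydroxypropan-2-yl)oxy]-3-methoxyphenyl}-2-[4-(3-hydroxypropyl)-2,6-dimethoxyphenoxy]propane-1,3-diol | COc1cc([C@H](O)[C@@H](CO)Oc2c(OC)cc(CCCO)cc2OC)ccc1OC(CO)CO | target

## Step count and risks

Total steps: 9. Longest linear sequence: 8 steps (1 → 2 → 4 → 8 → 10 → 11 → 12 → 15 → 16; steps 1, 2, 4, 5, 6, 7, 8, 9).

**Step 8 (key step).** The most likely failure is poor facial selection. The enol ether is bulky and electronically different from the alkyl- and aryl-substituted alkenes on which the reagent model rests, so the enantiomeric purity may be insufficient. The erythro relation should hold regardless, since it depends only on syn addition to the Z alkene. Lesser risks are boron leaking onto C8 (its oxidation would expel the phenol), β-elimination of the aryloxy group from the C7 borane before oxidation, and incomplete discrimination of the two alkenes by 9-BBN.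
Fallback: from 12, the side chain is hydroborated with 9-BBN as before and the enol ether with achiral BH3·SMe2. This keeps the erythro-specific syn addition and gives the racemic C7-borane F1. Oxidation gives racemic 15, which is resolved by preparative chromatography on a chiral stationary phase into 15 and its (1R,2S)-enantiomer F2. The route is rejoined at 15.

**Step 5.** Loss of geometric control is the main risk. If elimination from mesylate 9 proceeds in part by a stereospecific anti E2 path rather than E1cB, the erythro-rich aldol mixture would feed the E acrylate, and every per cent of E isomer becomes threo product in step 8.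
Fallback: from 7, the ester is saponified (LiOH) to 2-(4-allyl-2,6-dimethoxyphenoxy)acetic acid F3. F3 is condensed with 4 in a Perkin condensation (Ac2O, Et3N, heat), whose reversible conditions favour the acid with ring A trans to the carboxyl group, the (Z)-2-aryloxy-3-arylprop-2-enoic acid F4. Ethylation (EtI, K2CO3, DMF) returns to the route at 10.

**Step 2.** The Mitsunobu reaction may be sluggish, or the activated alcohol may eliminate, because the carbinol carbon of 2 is flanked by two silyloxymethyl groups.
Fallback: from 3, alkylation with diethyl bromomalonate (K2CO3, DMF) gives diethyl 2-(4-formyl-2-methoxyphenoxy)malonate F5. LiAlH4 reduces the aldehyde and both esters to 2-[4-(hydroxymethyl)-2-methoxyphenoxy]propane-1,3-diol F6. MnO2 oxidises only the benzylic alcohol to 4-[(1,3-dihydroxypropan-2-yl)oxy]-3-methoxybenzaldehyde F7. Bis-silylation (TBSCl, imidazole) returns to the route at 4.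

## Further compounds

F1 | step 8 | racemic erythro C7-borane (BH2 on C7) of 13; the 7S,8S enantiomer is drawn | B[C@@H](c1ccc(OC(CO[Si](C)(C)C(C)(C)C)CO[Si](C)(C)C(C)(C)C)c(OC)c1)[C@@H](CO[Si](C)(C)C(C)(C)C)Oc1c(OC)cc(CCCB2C3CCCC2CCC3)cc1OC
F2 | step 8 | (1R,2S)-enantiomer of 15 | COc1cc([C@@H](O)[C@H](CO[Si](C)(C)C(C)(C)C)Oc2c(OC)cc(CCCO)cc2OC)ccc1OC(CO[Si](C)(C)C(C)(C)C)CO[Si](C)(C)C(C)(C)C
F3 | step 5 | 2-(4-allyl-2,6-dimethoxyphenoxy)acetic acid | OC(=O)COc1c(OC)cc(CC=C)cc1OC
F4 | step 5 | (Z)-2-(4-allyl-2,6-dimethoxyphenoxy)-3-(4-{[1,3-bis(tert-butyldimethylsilyloxy)propan-2-yl]oxy}-3-methoxyphenyl)prop-2-enoic acid | OC(=O)/C(Oc1c(OC)cc(CC=C)cc1OC)=C/c1ccc(OC(CO[Si](C)(C)C(C)(C)C)CO[Si](C)(C)C(C)(C)C)c(OC)c1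
F5 | step 2 | diethyl 2-(4-formyl-2-methoxyphenoxy)malonate | CCOC(=O)C(Oc1ccc(C=O)cc1OC)C(=O)OCC
F6 | step 2 | 2-[4-(hydroxymethyl)-2-methoxyphenoxy]propane-1,3-diol | OCC(CO)Oc1ccc(CO)cc1OC
F7 | step 2 | 4-[(1,3-dihydroxypropan-2-yl)oxy]-3-methoxybenzaldehyde | OCC(CO)Oc1ccc(C=O)cc1OC
A1 | alternative 1 | 4-benzyl-3-[2-(4-allyl-2,6-dimethoxyphenoxy)acetyl]oxazolidin-2-one (one enantiomer; auxiliary stereocentre left unspecified in the SMILES of A1 and A2) | O=C(COc1c(OC)cc(CC=C)cc1OC)N1C(Cc2ccccc2)COC1=O
A2 | alternative 1 | 4-benzyl-3-[(2S,3S)-2-(4-allyl-2,6-dimethoxyphenoxy)-3-aryl-3-hydroxypropanoyl]oxazolidin-2-one (required anti adduct) | COc1cc([C@H](O)[C@@H](C(=O)N2C(Cc3ccccc3)COC2=O)Oc2c(OC)cc(CC=C)cc2OC)ccc1OC(CO[Si](C)(C)C(C)(C)C)CO[Si](C)(C)C(C)(C)C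
A3 | alternative 2 | ethyl (E)-3-(4-{[1,3-bis(tert-butyldimethylsilyloxy)propan-2-yl]oxy}-3-methoxyphenyl)prop-2-enoate | CCOC(=O)/C=C/c1ccc(OC(CO[Si](C)(C)C(C)(C)C)CO[Si](C)(C)C(C)(C)C)c(OC)c1
A4 | alternative 2 | ethyl (2R,3S)-3-aryl-2,3-dihydroxypropanoate (threo diol) | CCOC(=O)[C@H](O)[C@@H](O)c1ccc(OC(CO[Si](C)(C)C(C)(C)C)CO[Si](C)(C)C(C)(C)C)c(OC)c1
A5 | alternative 2 | ethyl (2R,3S)-3-aryl-3-hydroxy-2-[(4-nitrophenyl)sulfonyloxy]propanoate | CCOC(=O)[C@H](OS(=O)(=O)c1ccc(cc1)[N+](=O)[O-])[C@@H](O)c1ccc(OC(CO[Si](C)(C)C(C)(C)C)CO[Si](C)(C)C(C)(C)C)c(OC)c1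
A6 | alternative 3 | ethyl 2-(4-allyl-2,6-dimethoxyphenoxy)-3-aryl-3-oxopropanoate (racemic) | CCOC(=O)C(Oc1c(OC)cc(CC=C)cc1OC)C(=O)c1ccc(OC(CO[Si](C)(C)C(C)(C)C)CO[Si](C)(C)C(C)(C)C)c(OC)c1
A7 | alternative 3 | ethyl (2R,3S)-2-(4-allyl-2,6-dimethoxyphenoxy)-3-aryl-3-hydroxypropanoate (threo) | COc1cc([C@H](O)[C@H](C(=O)OCC)Oc2c(OC)cc(CC=C)cc2OC)ccc1OC(CO[Si](C)(C)C(C)(C)C)CO[Si](C)(C)C(C)(C)C
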